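- Whatever else happens in a closed flask, each target takes one substrate and one coupling partner, so c(target) stays within the smaller charge. In delta that is the coupling partner, the limiting reagent, at 600 mM, and your hunch of a target near that ceiling would be 42.9% of the substrate.

| flask | substrate | coupling partner | free catalyst | time |
|---|---|---|---|---|
| gamma | 300 mM | 600 mM | 15.0 mM |  |
| beta | 120 mM | 420 mM | 15.0 mM |  |
| eta | 300 mM | 1800 mM | 15.0 mM |  |
| epsilon | 600 mM | 600 mM | 15.0 mM |  |
| delta | 1400 mM | 600 mM | 15.0 mM | 65 min |

| run | time / min | [target] / mM |
|---|---|---|
| gamma run | 2.3 | 16.3 |
| gamma run | 7.1 | 48.8 |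
| gamma run | 14 | 78.4 |
| gamma run | 21 | 97.7 |
| gamma run | 31 | 116.8 |
| gamma run | 41 | 127.1 |
| gamma run | 52 | 131.8 |
| gamma run | 65 | 138.5 |
| beta run | 2.3 | 8.1 |
| beta run | 7.1 | 24.2 |
| beta run | 14 | 42.3 |
| beta run | 21 | 53.6 |
| beta run | 31 | 67.2 |
| beta run | 41 | 74.7 |
| beta run | 52 | 76.3 |
| beta run | 65 | 80.5 |
| eta run | 2.3 | 25.4 |
| eta run | 7.1 | 63.1 |
| eta run | 14 | 97.3 |
| eta run | 21 | 117.0 |
| eta run | 31 | 135.5 |
| eta run | 41 | 143.3 |
| eta run | 52 | 150.1 |
| eta run | 65 | 154.7 |
| epsilon run | 2.3 | 21.5 |
| epsilon run | 7.1 | 63.0 |
| epsilon run | 14 | 100.4 |
| epsilon run | 21 | 125.4 |
| epsilon run | 31 | 147.5 |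
| epsilon run | 41 | 162.0 |
| epsilon run | 52 | 168.6 |
| epsilon run | 65 | 174.6 |

(each reading ± 0.9 mM)

- the exponent of [coupling partner] in the starting rate at the charge of the gamma run (at the point where two percent of the substrate have become target)
- the exponent of [substrate] in the starting rate at the charge of the gamma run (at the point where two percent of the substrate have become target) (one fixed amount of target, the same in the runs compared)
- target in the delta run at 65 min, as a share of the substrate charged

- Overall: substrate + coupling partner -> target, with free catalyst as catalyst.
- Constant volume, constant temperature.
- An order is taken over about fifteen percent of the charge, up and down.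

- The readings speak against that ceiling: between its last two readings gamma added 6.70 mM, and the last of them, 138.5 mM, stands lower than the gamma substrate charge of 300 mM.
- So we would reckon with a time, not a ceiling. The run-out time τ, the time constant of an exponential approach to the last reading, taken from the gamma reading at 14 min, is 16.8 min.
- At 65 min that approach has 2.09% still open, so a delta flask with this τ stands at its plateau by then, and the question becomes how high that plateau lies.
- Our own reckoning takes the height from the substrate exponent between gamma and epsilon at 7.1 min, which reads 0.368. Scaling the last epsilon reading to the delta charge gives 239 mM, which is 17.0% of the substrate and lower than your ceiling.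
- That exponent spans a factor of 2.00 in substrate, so it is no local order, and for the two orders we would go with the forecast.
- The forecast gives 0.48 for the coupling partner, 0.43 for the substrate and 14.7% for delta, on the ground that “Their shape looks like catalyst dying”. Its delta figure is lower than ours.

    free catalyst + substrate → loaded catalyst + by-product (9.420 /M/min)
    loaded catalyst + coupling partner → target + free catalyst (5.124 /M/min)
    2 substrate → homo dimer (0.1818 /M/min)
    free catalyst + impurity → spent catalyst

- The flask gives 14.7% in delta, with exponents of 0.49 for the coupling partner and 0.53 for the substrate, the latter higher than the forecast's. A fit in which the catalyst dies in pairs leaves a root mean square residual of 22 in units of the scatter. Divided by τ, the 205 mM of target in delta reads as a starting rate of 12.2 mM/min, supposing delta keeps the τ of gamma. Carried to epsilon with its last reading, τ puts a quarter of the substrate charged at 32.9 min, and the epsilon flask reaches it at 31.9 min.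

The runs were computed on assumed constants; noise was put on by code.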